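**Plan**

1. Numbering used throughout: ring C1 (C=O), C2=C3, C4 (OMe), C5 (CH2), C6 (quaternary, allyl); side chain C8 (CHMe), C9 (its methyl), C7 (aryl C=O). Enabling feature: in the six-membered ring, oxygen sits on C1 and on C4, the two carbons either side of the C2=C3 double bond, and C6 carries C8. This is the retron of a Diels–Alder addition of a 1,4-dioxygenated butadiene (C1–C4) to the C5=C6 double bond of an acrolein whose formyl carbon is C8.
2. Retrosynthetic cuts, in order: C7–aryl (aryllithium on a lactone), C8–C9 (enolate methylation), C7–C8 (one-carbon Wittig homologation), then C1–C6 and C4–C5 together (the cycloaddition).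
3. Forward: the carbocycle is made first (step 3) from 2-allylacrolein and an E,E-1,4-bis(silyloxy)butadiene. The chain is grown from C8 to C7 and tied through C7 to the C4 oxygen as a bridged δ-lactone, which distinguishes the C4 oxygen from the C1 oxygen and is the template for C8. The lactone is opened by 3,4-dimethoxyphenyllithium, C4–OH is methylated, and C1 is desilylated and oxidised.
4. Stereochemistry: C6 comes from the chiral oxazaborolidinium catalyst (enal enantioface). C4 and the temporary C1 centre come from the E,E diene geometry and the endo transition state, which place both oxygens cis to C8. C8 comes from methylation of the rigid bicyclic lactone enolate on the face anti to the C6–C1 bond.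

Key step: step 3

Assumption: the (S)-diphenylprolinol-derived oxazaborolidinium ion is taken to bind 2-allylacrolein through boron with a formyl C–H···O contact and to leave open the Cα face that leads to (6R); if the sense proved opposite, the mirror-image catalyst would be used.

**Route**

Step 1
Reactants: 1 pent-4-enal; 2 formaldehyde (37% aqueous solution)
Product: 3 2-methylidenepent-4-enal (2-allylacrolein)
Conditions: pyrrolidine (10 mol%), propanoic acid (10 mol%), i-PrOH, 45 °C
Reagents that add atoms: none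
Why: Amine-catalysed α-methylenation (Mannich condensation–elimination through enamine and iminium ions) of an unbranched aldehyde with formaldehyde is a standard entry to 2-substituted acroleins, and the remote terminal alkene is inert.

Step 2
Reactants: 4 (1E,3E)-buta-1,3-diene-1,4-diyl diacetate
Product: 6 (1E,3E)-1,4-bis(tert-butyldimethylsilyloxy)buta-1,3-diene, via dilithium dienediolate 5 (not isolated)
Conditions: MeLi (4.2 equiv), THF, −78 → 0 °C; then t-BuMe2SiCl (2.4 equiv), DMPU, −78 °C → rt
Reagents that add atoms: tert-butyldimethylsilyl chloride, CC(C)(C)[Si](C)(C)Cl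
Why: Cleavage of an enol acetate with MeLi gives the lithium enolate with retention of double-bond geometry, so O-silylation of the dienediolate should deliver the E,E bis(silyl dienol ether) without the geometric mixtures expected from enol silylation of succinaldehyde.

Step 3
Reactants: 3 2-methylidenepent-4-enal; 6 (1E,3E)-1,4-bis(tert-butyldimethylsilyloxy)buta-1,3-diene
Product: 7 (1S,2R,5R)-2,5-bis(tert-butyldimethylsilyloxy)-1-(prop-2-en-1-yl)cyclohex-3-ene-1-carbaldehyde (formyl cis to both silyloxy groups)
Conditions: N-protonated (S)-3,3-diphenyl-1-(2-methylphenyl)tetrahydro-1H,3H-pyrrolo[1,2-c][1,3,2]oxazaborole triflimide, [C24H25BNO][N(SO2CF3)2], made from the oxazaborolidine and HN(SO2CF3)2 (20 mol%); 6 (1.5 equiv), CH2Cl2, −78 °C; Et3N quench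
Reagents that add atoms: none
Why: Binding of the formyl oxygen of 3 to the cationic boron lowers the enal LUMO and holds the s-trans enal against one phenyl group of the catalyst, so the diene reaches only the open Cα face in a concerted but asynchronous [4+2] addition in which bonding at the unsubstituted C5 terminus runs ahead of bonding at C6. The closest known reaction type is the oxazaborolidinium-catalysed Diels–Alder reaction of 2-substituted acroleins (methacrolein, 2-bromoacrolein) with acyclic and oxygenated dienes. The six-membered ring is closed by intermolecular suprafacial cycloaddition, C1–C6 and C4–C5 forming in the same step. C6 is set by the catalyst-controlled enantioface of the enal; C1 and C4 are cis to each other because the E,E geometry of the diene is transferred suprafacially, and both are cis to the formyl carbon C8 through the endo transition state, favoured for 2-substituted acroleins and acyclic 1-oxygenated dienes by formyl–diene secondary overlap under Lewis acid activation. The symmetric diene removes any regiochemical question; what the step needs is enantiofacial and endo selectivity and cycloaddition in preference to Mukaiyama-type addition or protodesilylation of the dienol ether, which the low temperature, the non-nucleophilic triflimide counter-ion and the robust tert-butyldimethylsilyl groups are meant to secure.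

Step 4
Reactants: 7 (1S,2R,5R)-2,5-bis(tert-butyldimethylsilyloxy)-1-(prop-2-en-1-yl)cyclohex-3-ene-1-carbaldehyde
Product: 8 (3R,4R,6R)-3,6-bis(tert-butyldimethylsilyloxy)-4-(2-methoxyethenyl)-4-(prop-2-en-1-yl)cyclohex-1-ene (E/Z mixture at the enol ether)
Conditions: MeOCH2PPh3Cl (3 equiv), KN(SiMe3)2 (2.8 equiv), THF, 0 °C; then 7, 0 °C → rt
Reagents that add atoms: (methoxymethyl)triphenylphosphonium chloride, COC[P+](c1ccccc1)(c1ccccc1)c1ccccc1.[Cl-]
Why: Wittig methoxymethylenation with the small, reactive ylide is reliable on α-quaternary aldehydes, there is no α-hydrogen through which the silyloxy group could be eliminated, and the enol ether geometry is of no consequence.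

Step 5
Reactants: 8 (3R,4R,6R)-3,6-bis(tert-butyldimethylsilyloxy)-4-(2-methoxyethenyl)-4-(prop-2-en-1-yl)cyclohex-1-ene
Product: 11 (1R,5R,6R)-6-(tert-butyldimethylsilyloxy)-5-(prop-2-en-1-yl)-2-oxabicyclo[3.3.1]non-7-en-3-ol (anomer mixture), via bis-silyl aldehyde 9 (not isolated), via hydroxy aldehyde 10 (not isolated)
Conditions: AcOH/THF/H2O (3:1:1), rt → 40 °C
Reagents that add atoms: water, O
Why: Acid hydrolysis of the enol ether gives the C7 aldehyde, the same medium should cleave the silyl ether at C4 (flanked by a CH2) well before the neopentyl one at C1 next to the quaternary C6, and the freed hydroxyl, cis-1,3 to the side chain, should close on the aldehyde as a six-membered bridged hemiacetal whose anomers converge in step 6.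

Step 6
Reactants: 11 (1R,5R,6R)-6-(tert-butyldimethylsilyloxy)-5-(prop-2-en-1-yl)-2-oxabicyclo[3.3.1]non-7-en-3-ol
Product: 12 (1R,5R,6R)-6-(tert-butyldimethylsilyloxy)-5-(prop-2-en-1-yl)-2-oxabicyclo[3.3.1]non-7-en-3-one
Conditions: 2,2,6,6-tetramethylpiperidin-1-oxyl (10 mol%), PhI(OAc)2 (1.5 equiv), CH2Cl2, rt
Reagents that add atoms: none
Why: Oxoammonium-mediated oxidation of a lactol to the lactone is selective for the hemiacetal and should leave the silyl ether and both alkenes untouched.

Step 7
Reactants: 12 (1R,5R,6R)-6-(tert-butyldimethylsilyloxy)-5-(prop-2-en-1-yl)-2-oxabicyclo[3.3.1]non-7-en-3-one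
Product: 13 (1R,4S,5R,6R)-6-(tert-butyldimethylsilyloxy)-4-methyl-5-(prop-2-en-1-yl)-2-oxabicyclo[3.3.1]non-7-en-3-one
Conditions: LiN(i-Pr)2 (1.1 equiv), THF, −78 °C; MeI (3 equiv), −78 → −40 °C
Reagents that add atoms: iodomethane, CI
Why: In this lactone enolate alkylation the C1–C2=C3 bridge with its cis silyloxy group covers one face of the C7=C8 enolate, so MeI should add axially on the open face anti to the C6–C1 bond, which places the methyl group at C8 in the (S) configuration of the target.

Step 8
Reactants: 13 (1R,4S,5R,6R)-6-(tert-butyldimethylsilyloxy)-4-methyl-5-(prop-2-en-1-yl)-2-oxabicyclo[3.3.1]non-7-en-3-one; 14 4-bromo-1,2-dimethoxybenzene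
Product: 16 (2S)-2-[(1R,2R,5R)-2-(tert-butyldimethylsilyloxy)-5-hydroxy-1-(prop-2-en-1-yl)cyclohex-3-en-1-yl]-1-(3,4-dimethoxyphenyl)propan-1-one, via 3,4-dimethoxyphenyllithium 15 (not isolated)
Conditions: 14, n-BuLi (1.15 equiv), THF, −78 °C; then 13, −78 → −40 °C; AcOH, −78 °C
Reagents that add atoms: none
Why: Bromine–lithium exchange followed by mono-addition of the aryllithium to a lactone at low temperature gives the aryl ketone, because the resulting α-branched ketone next to a quaternary carbon resists a second addition, and the cold acetic acid quench protects C8 from epimerisation.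

Step 9
Reactants: 16 (2S)-2-[(1R,2R,5R)-2-(tert-butyldimethylsilyloxy)-5-hydroxy-1-(prop-2-en-1-yl)cyclohex-3-en-1-yl]-1-(3,4-dimethoxyphenyl)propan-1-one
Product: 17 (2S)-2-[(1R,2R,5R)-2-(tert-butyldimethylsilyloxy)-5-methoxy-1-(prop-2-en-1-yl)cyclohex-3-en-1-yl]-1-(3,4-dimethoxyphenyl)propan-1-one
Conditions: MeOSO2CF3 (3 equiv), 2,6-di-tert-butyl-4-methylpyridine (4 equiv), CH2Cl2, 0 °C → rt
Reagents that add atoms: methyl trifluoromethanesulfonate, COS(=O)(=O)C(F)(F)F
Why: O-alkylation of the unhindered allylic C4 alcohol with methyl triflate and a hindered pyridine is a non-basic etherification, so no enolate forms at C8 and the δ-hydroxy aryl ketone, expected to stay open-chain, is methylated on the alcohol oxygen.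

Step 10
Reactants: 17 (2S)-2-[(1R,2R,5R)-2-(tert-butyldimethylsilyloxy)-5-methoxy-1-(prop-2-en-1-yl)cyclohex-3-en-1-yl]-1-(3,4-dimethoxyphenyl)propan-1-one
Product: 18 (2S)-1-(3,4-dimethoxyphenyl)-2-[(1R,2R,5R)-2-hydroxy-5-methoxy-1-(prop-2-en-1-yl)cyclohex-3-en-1-yl]propan-1-one
Conditions: Bu4NF (3 equiv), AcOH (3 equiv), THF, rt → 45 °C
Reagents that add atoms: none
Why: Fluoride desilylation removes the hindered C1 silyl ether, and buffering with acetic acid keeps the medium from epimerising C8 or dehydrating the γ-hydroxy ketone.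

Step 11
Reactants: 18 (2S)-1-(3,4-dimethoxyphenyl)-2-[(1R,2R,5R)-2-hydroxy-5-methoxy-1-(prop-2-en-1-yl)cyclohex-3-en-1-yl]propan-1-one
Product: 19 (4R,6R)-6-[(2S)-1-(3,4-dimethoxyphenyl)-1-oxopropan-2-yl]-4-methoxy-6-(prop-2-en-1-yl)cyclohex-2-en-1-one
Conditions: 1,1,1-triacetoxy-1,1-dihydro-1,2-benziodoxol-3(1H)-one (Dess–Martin periodinane, 1.5 equiv), CH2Cl2, 0 °C → rt
Reagents that add atoms: none
Why: Dess–Martin oxidation converts the secondary allylic alcohol into the enone under near-neutral conditions that leave C8 and the allylic methyl ether alone, any cyclic hemiketal with the C7 ketone draining through the open hydroxy ketone.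

**Compound list**

1 | pent-4-enal | C=CCCC=O | starting material
2 | formaldehyde (37% aqueous solution) | C=O | starting material
3 | 2-methylidenepent-4-enal (2-allylacrolein) | C=CCC(=C)C=O | intermediate
4 | (1E,3E)-buta-1,3-diene-1,4-diyl diacetate | CC(=O)O/C=C/C=C/OC(C)=O | starting material
5 | dilithium (1E,3E)-buta-1,3-diene-1,4-diolate | [Li+].[Li+].[O-]/C=C/C=C/[O-] | intermediate (not isolated)
6 | (1E,3E)-1,4-bis(tert-butyldimethylsilyloxy)buta-1,3-diene | CC(C)(C)[Si](C)(C)O/C=C/C=C/O[Si](C)(C)C(C)(C)C | intermediate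
7 | (1S,2R,5R)-2,5-bis(tert-butyldimethylsilyloxy)-1-(prop-2-en-1-yl)cyclohex-3-ene-1-carbaldehyde | C=CC[C@]1(C=O)C[C@@H](O[Si](C)(C)C(C)(C)C)C=C[C@H]1O[Si](C)(C)C(C)(C)C | intermediate
8 | (3R,4R,6R)-3,6-bis(tert-butyldimethylsilyloxy)-4-(2-methoxyethenyl)-4-(prop-2-en-1-yl)cyclohex-1-ene (E/Z mixture) | C=CC[C@]1(C=COC)C[C@@H](O[Si](C)(C)C(C)(C)C)C=C[C@H]1O[Si](C)(C)C(C)(C)C | intermediate
9 | 2-[(1R,2R,5R)-2,5-bis(tert-butyldimethylsilyloxy)-1-(prop-2-en-1-yl)cyclohex-3-en-1-yl]acetaldehyde | C=CC[C@]1(CC=O)C[C@@H](O[Si](C)(C)C(C)(C)C)C=C[C@H]1O[Si](C)(C)C(C)(C)C | intermediate (not isolated)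
10 | 2-[(1R,2R,5R)-2-(tert-butyldimethylsilyloxy)-5-hydroxy-1-(prop-2-en-1-yl)cyclohex-3-en-1-yl]acetaldehyde | C=CC[C@]1(CC=O)C[C@@H](O)C=C[C@H]1O[Si](C)(C)C(C)(C)C | intermediate (not isolated)
11 | (1R,5R,6R)-6-(tert-butyldimethylsilyloxy)-5-(prop-2-en-1-yl)-2-oxabicyclo[3.3.1]non-7-en-3-ol (anomer mixture) | C=CC[C@]1(CC2O)C[C@@H](O2)C=C[C@H]1O[Si](C)(C)C(C)(C)C | intermediate
12 | (1R,5R,6R)-6-(tert-butyldimethylsilyloxy)-5-(prop-2-en-1-yl)-2-oxabicyclo[3.3.1]non-7-en-3-one | C=CC[C@]1(CC2=O)C[C@@H](O2)C=C[C@H]1O[Si](C)(C)C(C)(C)C | intermediate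
13 | (1R,4S,5R,6R)-6-(tert-butyldimethylsilyloxy)-4-methyl-5-(prop-2-en-1-yl)-2-oxabicyclo[3.3.1]non-7-en-3-one | C=CC[C@]1([C@H](C)C2=O)C[C@@H](O2)C=C[C@H]1O[Si](C)(C)C(C)(C)C | intermediate
14 | 4-bromo-1,2-dimethoxybenzene | COc1ccc(Br)cc1OC | starting material
15 | 3,4-dimethoxyphenyllithium | COc1ccc([Li])cc1OC | intermediate (not isolated)
16 | (2S)-2-[(1R,2R,5R)-2-(tert-butyldimethylsilyloxy)-5-hydroxy-1-(prop-2-en-1-yl)cyclohex-3-en-1-yl]-1-(3,4-dimethoxyphenyl)propan-1-one | C=CC[C@]1([C@H](C)C(=O)c2ccc(OC)c(OC)c2)C[C@@H](O)C=C[C@H]1O[Si](C)(C)C(C)(C)C | intermediate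
17 | (2S)-2-[(1R,2R,5R)-2-(tert-butyldimethylsilyloxy)-5-methoxy-1-(prop-2-en-1-yl)cyclohex-3-en-1-yl]-1-(3,4-dimethoxyphenyl)propan-1-one | C=CC[C@]1([C@H](C)C(=O)c2ccc(OC)c(OC)c2)C[C@@H](OC)C=C[C@H]1O[Si](C)(C)C(C)(C)C | intermediate
18 | (2S)-1-(3,4-dimethoxyphenyl)-2-[(1R,2R,5R)-2-hydroxy-5-methoxy-1-(prop-2-en-1-yl)cyclohex-3-en-1-yl]propan-1-one | C=CC[C@]1([C@H](C)C(=O)c2ccc(OC)c(OC)c2)C[C@@H](OC)C=C[C@H]1O | intermediate
19 | (4R,6R)-6-[(2S)-1-(3,4-dimethoxyphenyl)-1-oxopropan-2-yl]-4-methoxy-6-(prop-2-en-1-yl)cyclohex-2-en-1-one | C=CC[C@]1([C@H](C)C(=O)c2ccc(OC)c(OC)c2)C[C@@H](OC)C=CC1=O | target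

**Count**

Total steps: 11. Longest linear sequence: 10 steps (1 → 3 → 7 → … → 19, or equally 4 → 6 → 7 → … → 19).

**Steps most likely to fail, with fallbacks**

Step 3. The cationic boron acid may consume the silyl dienol ether (protodesilylation, Mukaiyama-type conjugate addition), or enantiofacial or endo control may be inadequate. The fallback gives up catalysis and resolves. It sets out from 3 and 6: heating them in toluene at 60–80 °C without catalyst should give the endo adduct as a racemate, that is 7 together with its mirror image, (1R,2S,5S)-2,5-bis(tert-butyldimethylsilyloxy)-1-(prop-2-en-1-yl)cyclohex-3-ene-1-carbaldehyde F1. Condensation of the mixture with (1R,2R)-N,N'-dimethyl-1,2-diphenylethane-1,2-diamine (Et2O, 4 Å molecular sieves) should give two diastereomeric aminals separable on silica, the 1,3-dimethyl-4,5-diphenylimidazolidine aminal of 7 F2 and the corresponding aminal of the mirror-image aldehyde F3. Brief two-phase hydrolysis of the first (0.5 M aqueous HCl/Et2O, 0 °C) should release 7, where the route is rejoined.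

Step 5. The acid may fail to tell the two silyl ethers apart: both may be lost, with closure of the five-membered hemiacetal through the C1 hydroxyl, or cleavage at C4 may be sluggish. The fallback moves the differentiation from rate to protecting-group identity and sets out from 8. Bu4NF in THF should remove both silyl groups to give (1R,4R,5R)-5-(2-methoxyethenyl)-5-(prop-2-en-1-yl)cyclohex-2-ene-1,4-diol F4. Et3SiCl/imidazole at −40 °C should silylate only the unhindered C4 hydroxyl, giving the C4 triethylsilyl ether of that diol F5. t-BuMe2SiOSO2CF3/2,6-lutidine should then cap the neopentyl C1 hydroxyl, giving the C4 triethylsilyl C1 tert-butyldimethylsilyl bis-ether F6. AcOH/THF/H2O at room temperature, which removes a triethylsilyl ether far faster than a tert-butyldimethylsilyl ether, should then cleave the C4 ether and hydrolyse the enol ether in one operation, so that the lactol 11 is reached and the route continues with step 6.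

Step 8. The aryllithium may enolise the hindered lactone instead of adding (lactone returned, C8 exposed to epimerisation), or may add twice. The fallback transfers the acyl group from an open-chain N-methoxy-N-methylamide and sets out from 13. MeNH(OMe)·HCl/AlMe3 (CH2Cl2, 0 °C → rt) should open the lactone to (2S)-2-[(1R,2R,5R)-2-(tert-butyldimethylsilyloxy)-5-hydroxy-1-(prop-2-en-1-yl)cyclohex-3-en-1-yl]-N-methoxy-N-methylpropanamide F7. Ag2O/MeI should methylate the C4 hydroxyl under neutral conditions to give the corresponding 5-methoxy amide F8. The aryllithium 15 should then add once, through the chelated tetrahedral intermediate, to give 17 directly, so that the route is rejoined at step 10.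

**Further compounds**

F1 | step 3 | (1R,2S,5S)-2,5-bis(tert-butyldimethylsilyloxy)-1-(prop-2-en-1-yl)cyclohex-3-ene-1-carbaldehyde (mirror image of 7) | C=CC[C@@]1(C=O)C[C@H](O[Si](C)(C)C(C)(C)C)C=C[C@@H]1O[Si](C)(C)C(C)(C)C
F2 | step 3 | aminal of 7 with (1R,2R)-N,N'-dimethyl-1,2-diphenylethane-1,2-diamine (1,3-dimethyl-4,5-diphenylimidazolidin-2-yl in place of formyl) | C=CC[C@]1(C2N(C)[C@H](c3ccccc3)[C@@H](c3ccccc3)N2C)C[C@@H](O[Si](C)(C)C(C)(C)C)C=C[C@H]1O[Si](C)(C)C(C)(C)C
F3 | step 3 | aminal of F1 with the same (1R,2R)-diamine | C=CC[C@@]1(C2N(C)[C@H](c3ccccc3)[C@@H](c3ccccc3)N2C)C[C@H](O[Si](C)(C)C(C)(C)C)C=C[C@@H]1O[Si](C)(C)C(C)(C)C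
F4 | step 5 | (1R,4R,5R)-5-(2-methoxyethenyl)-5-(prop-2-en-1-yl)cyclohex-2-ene-1,4-diol (E/Z mixture) | C=CC[C@]1(C=COC)C[C@@H](O)C=C[C@H]1O
F5 | step 5 | C4 triethylsilyl ether of F4 (silyl on the hydroxyl remote from the quaternary carbon) | C=CC[C@]1(C=COC)C[C@@H](O[Si](CC)(CC)CC)C=C[C@H]1O
F6 | step 5 | C4 triethylsilyl C1 tert-butyldimethylsilyl bis-ether of F4 | C=CC[C@]1(C=COC)C[C@@H](O[Si](CC)(CC)CC)C=C[C@H]1O[Si](C)(C)C(C)(C)C
F7 | step 8 | (2S)-2-[(1R,2R,5R)-2-(tert-butyldimethylsilyloxy)-5-hydroxy-1-(prop-2-en-1-yl)cyclohex-3-en-1-yl]-N-methoxy-N-methylpropanamide | C=CC[C@]1([C@H](C)C(=O)N(C)OC)C[C@@H](O)C=C[C@H]1O[Si](C)(C)C(C)(C)C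
F8 | step 8 | (2S)-2-[(1R,2R,5R)-2-(tert-butyldimethylsilyloxy)-5-methoxy-1-(prop-2-en-1-yl)cyclohex-3-en-1-yl]-N-methoxy-N-methylpropanamide | C=CC[C@]1([C@H](C)C(=O)N(C)OC)C[C@@H](OC)C=C[C@H]1O[Si](C)(C)C(C)(C)C
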